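## Analysis of the target

Stenosporic acid 12 is a para-depside: two benzene rings joined by one aryl ester, with no further ring and no stereocentre, so no configuration has to be set or related. Ring A is the acyl half, a benzoyl group with OH at C2, OMe at C4 and propyl at C6. Ring B is a benzoic acid with OH at C2, the ester oxygen at C4 and pentyl at C6. The sensitive groups are the aryl ester (an activated ester, cleaved by hydroxide, alkoxide or amines), the ring B salicylic acid (it decarboxylates when the ring is electron-rich and the medium hot or acidic) and the free phenols (oxidisable). The difficulty lies in the oxygen pattern, not the skeleton: a classical synthesis must tell four phenolic oxygens apart, mask the ring B acid, and esterify with a ring A acid that is flanked on both sides and hydrogen-bonded. The route rests on the fact that both free phenols sit next to a carbonyl-bearing carbon. Ring A C2-OH is ortho to C1, which carries the depside C=O, and ring B C2-OH is ortho to C1, which carries the carboxyl group; the other ortho position of each ring (C6) holds the alkyl chain. In the deoxy depside 10, which lacks both hydroxyls, each carbonyl therefore has exactly one ortho C-H bond and can act as a directing group for a final oxygenation.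

## Retrosynthetic reasoning

**12 to 10 (through 11).** The first cut removes the aryl C-O bonds at ring A C2 and ring B C2, leading back to 10, where these positions carry hydrogen. These two oxygens cause the chelation, the phenol differentiation and the decarboxylation risk, so taking them out first leaves only phenol-free, robust arenes upstream. In the forward direction each carbonyl must guide the metal to its single free ortho C-H bond, and the oxidant must turn both carbon-metal bonds into C-O bonds. The oxygens arrive masked as the bis(trifluoroacetate) 11, which aqueous workup opens to 12.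

**10 to 9.** The carboxyl group of 10 is traced to the benzyl ester 9. Hydrogenolysis is neither basic nor nucleophilic, so it frees the acid without touching the aryl ester.

**9 to 7 and 8.** The ring B-pentyl bond is cut to the aryl bromide 7 and pentylzinc bromide 8. The bromide is ortho to an ester, which speeds oxidative addition, and an alkylzinc halide tolerates both esters. Making this bond after the ester union means no free phenol ever meets the organozinc.

**7 to 4 and 6.** The depside C-O bond is cut to acid 4 and phenol 6. This is the convergent cut. Acid 4 has one ortho substituent and no chelated hydroxyl, so its esterification is easier than that of the fully oxygenated ring A acid.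

**6 to 5.** The benzyl ester of 6 comes from the bromo hydroxy acid 5 by alkylating the carboxylate only; the gap in acidity between carboxyl and phenol provides the selectivity.

**4 to 3, then 1 and 2.** Acid 4 comes from its methyl ester 3 by saponification. The ring A-propyl bond of 3 is cut to bromo ester 1 and propylzinc bromide 2, the same cross-coupling logic as on ring B.

## Alternatives that were turned down

**Alternative 1:** Ring A is taken apart at C1-C2 and C5-C6 into two pieces. One is the diene 1,3-dimethoxy-1-(trimethylsilyloxy)buta-1,3-diene A1. The other is the ring B aryl hex-2-ynoate A2, that is benzyl 2-(tert-butyldimethylsilyloxy)-4-(hex-2-ynoyloxy)-6-pentylbenzoate.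
- **Forward reaction:** a [4+2] addition of A1 across the triple bond of A2, then loss of methanol and of the trimethylsilyl group, gives the arene A3.
- **For:** the CH2 terminus of A1 attacks the propyl-bearing alkyne carbon of A2 and the ketene acetal carbon ends next to the ester, so 2-OH, 4-OMe and 6-propyl fall into place without any selective methylation. Cycloadditions of this type with acetylenic esters are established, and on predictability this key step is stronger than the chosen one.
- **Against:** the dienophile A2 must carry a fully oxygenated, triply differentiated ring B (benzyl ester, silyl ether on the chelated hydroxyl, ynoate on the other). A beta-alkyl ynoate is a sluggish dienophile, and at the temperature needed the ketene acetal can attack the activated aryl ester of A2 or lose its silyl group. Two deprotections follow the key step.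
- **Comparison:** the chosen route offers seven steps from simple haloarenes and no phenol protecting groups, at the price of an unprecedented last step.

**Alternative 2:** Ring B is cut at two adjacent bonds, C6-pentyl and C1-carboxyl, back to the aryne 3,5-dimethoxybenzyne A5. The aryne is generated from 1-fluoro-3,5-dimethoxybenzene A4 by lithiation next to fluorine and loss of fluoride.
- **Forward reaction:** pentylmagnesium bromide A6 adds to the aryne carbon of A5 remote from the neighbouring methoxy group, the aryl-magnesium bond forms beside that oxygen, and carboxylation gives 2,4-dimethoxy-6-pentylbenzoic acid A7.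
- **For:** one flask sets the alkyl/carboxyl pair with regiochemistry governed by a well-understood inductive effect, from cheap materials. On precedent for its own key step it is stronger than the chosen route.
- **Against:** it solves only ring B and delivers it as the bis(methyl ether) A7. Both ethers must be cleaved with BBr3 or AlCl3 on an acid that decarboxylates easily once the phenols are free. The acid must then be protected, ring A made separately with its own oxygen differentiation, the halves joined selectively and the product deprotected. Lithiation between the two methoxy groups of A4 also competes.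
- **Comparison:** the chosen route is about half as long and brings the oxygens in as trifluoroacetates that leave on workup, not as methyl ethers that need harsh removal.

**Alternative 3:** The depside C-O bond and ring A C1-C6 are cut together. Ring A is carried as the open-chain diketo-dioxinone A8 and ring B as benzyl 2,4-dihydroxy-6-pentylbenzoate A9.
- **Forward reaction:** heating A8 opens the dioxinone to the acylketene A10 with loss of acetone, the non-chelated 4-OH of A9 traps it to give the triketo aryl ester A11, and aldol closure with dehydration gives the resorcylate depside A12.
- **For:** it is biomimetic and convergent, forms the ester and ring A in one operation, and the ring A oxygen pattern is inherent in the chain. On convergence, and on having the oxygens built in, it is stronger than the chosen route.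
- **Against:** A12 still needs selective methylation of the ring A 4-OH beside two chelated phenols, then hydrogenolysis. A8 takes several steps, and A9 must be made from an already oxygenated ring B. In A11 the aryloxide is a good leaving group, so closure through oxygen to a hydroxypyrone, expelling ring B, competes with the C-C aldol.
- **Comparison:** the chosen route is shorter, has no methylation selectivity to solve, and carries only stable, non-enolisable intermediates until its last step.

Key step: step 7

## Route

Assumptions: compounds 1 and 5 and THF solutions of 2 and 8 are taken as commercial. In the medium of step 7 the carboxyl group of 10 is expected to exchange reversibly with its mixed trifluoroacetic anhydride, which reverts to the acid on aqueous workup and is not treated as a separate compound.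

Step 1
Reactants: 1 methyl 2-bromo-4-methoxybenzoate; 2 propylzinc bromide
Product: 3 methyl 4-methoxy-2-propylbenzoate
Conditions: PdCl2(dppf) (3 mol%), THF, 50 °C
Reagents that add atoms: none
Why: Negishi coupling; zerovalent palladium inserts readily into the C-Br bond ortho to the ester, the alkylzinc halide transmetalates without attacking the ester, and the wide bite angle of dppf favours reductive elimination over beta-hydride elimination.

Step 2
Reactants: 3 methyl 4-methoxy-2-propylbenzoate
Product: 4 4-methoxy-2-propylbenzoic acid
Conditions: LiOH, THF/MeOH/H2O, 60 °C; then 1 M HCl
Reagents that add atoms: lithium hydroxide, [Li+].[OH-]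
Why: Saponification by acyl-oxygen cleavage; a single ortho substituent slows but does not block hydroxide attack, and nothing else in 3 is base-sensitive.

Step 3
Reactants: 5 2-bromo-4-hydroxybenzoic acid
Product: 6 benzyl 2-bromo-4-hydroxybenzoate
Conditions: BnBr (1.05 equiv), KHCO3, DMF, 40 °C
Reagents that add atoms: benzyl bromide, BrCc1ccccc1
Why: Chemoselective SN2 alkylation of the carboxylate; hydrogencarbonate deprotonates the acid but not the phenol, so the phenol stays free for step 4.

Step 4
Reactants: 4 4-methoxy-2-propylbenzoic acid; 6 benzyl 2-bromo-4-hydroxybenzoate
Product: 7 benzyl 2-bromo-4-[(4-methoxy-2-propylbenzoyl)oxy]benzoate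
Conditions: DCC, DMAP (0.1 equiv), CH2Cl2, 0 °C to rt
Reagents that add atoms: none
Why: Steglich esterification; the carbodiimide activates the acid, DMAP relays the acyl group to the phenol, and the acid has only one ortho substituent and no chelated hydroxyl.

Step 5
Reactants: 7 benzyl 2-bromo-4-[(4-methoxy-2-propylbenzoyl)oxy]benzoate; 8 pentylzinc bromide
Product: 9 benzyl 4-[(4-methoxy-2-propylbenzoyl)oxy]-2-pentylbenzoate
Conditions: PdCl2(dppf) (5 mol%), THF, 45 °C
Reagents that add atoms: none
Why: Negishi coupling; the bromide ortho to the benzyl ester is activated for oxidative addition, and the alkylzinc halide is not nucleophilic enough to attack the aryl or benzyl ester at this temperature.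

Step 6
Reactants: 9 benzyl 4-[(4-methoxy-2-propylbenzoyl)oxy]-2-pentylbenzoate
Product: 10 4-[(4-methoxy-2-propylbenzoyl)oxy]-2-pentylbenzoic acid
Conditions: H2 (1 atm), 10% Pd/C, EtOAc, rt
Reagents that add atoms: none
Why: Hydrogenolysis of the benzylic C-O bond under neutral conditions; the aryl ester, the methyl ether and both arenes are inert to it.

Step 7
Reactants: 10 4-[(4-methoxy-2-propylbenzoyl)oxy]-2-pentylbenzoic acid
Product: 12 stenosporic acid (2-hydroxy-4-[(2-hydroxy-4-methoxy-6-propylbenzoyl)oxy]-6-pentylbenzoic acid), via bis(trifluoroacetate) 11 (not isolated)
Conditions: [RuCl2(p-cymene)]2 (5 mol%), PhI(OCOCF3)2 (2.6 equiv), CF3CO2H/(CF3CO)2O 4:1, 80 °C; then aq. Na2S2O3, H2O/THF, rt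
Reagents that add atoms: phenyliodine bis(trifluoroacetate), O=C(OI(OC(=O)C(F)(F)F)c1ccccc1)C(F)(F)F; trifluoroacetic acid, OC(=O)C(F)(F)F
Why: Proposed new method: chloride-trifluoroacetate exchange on [RuCl2(p-cymene)]2 should give a divalent ruthenium trifluoroacetate that binds a carbonyl oxygen (the depside C=O for ring A, the carboxyl C=O or its ruthenium carboxylate for ring B) and cleaves the one ortho C-H bond by carboxylate-assisted concerted metalation-deprotonation to a five-membered ruthenacycle. PhI(OCOCF3)2 should oxidise this to a tetravalent ruthenium aryl trifluoroacetate, C-O reductive elimination should release the aryl trifluoroacetate and divalent ruthenium, and the cycle should repeat at the second carbonyl to give 11, which water cleaves to 12 at room temperature. The phenolic oxygens thus come from trifluoroacetate, which passes freely between the iodane and the solvent acid. The closest known reaction type is ortho C-H hydroxylation of single alkyl benzoates, aryl ketones and benzamides with divalent ruthenium, and of benzoic acids with divalent palladium; a twofold version on a depside, directed by an aryl ester and a free carboxyl group, has not been shown. No ring closes and no stereocentre forms. The step needs oxygenation at C6-H of each ring of 10 (C2 of each ring in 12) and not at ring B C3-H or C5-H, which the depside carbonyl could reach through a six-membered ruthenacycle across the ester oxygen, nor at ring A C3-H or C5-H beside the methoxy group. This should hold because each carbonyl has a single free ortho position (the other carries propyl or pentyl), five-membered chelation by a weak oxygen donor is favoured over six-membered chelation across the twisted aryl ester, and the position para to the methoxy group, where undirected oxidation would begin, is occupied by the carbonyl carbon. Each new oxygen appears as an electron-poor trifluoroacetate, which should suppress over-oxidation and decarboxylation of the salicylate, and the anhydrous acid should leave the depside ester intact.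

## Compound list

1 | methyl 2-bromo-4-methoxybenzoate | COC(=O)c1ccc(OC)cc1Br | starting material
2 | propylzinc bromide | CCC[Zn]Br | starting material
3 | methyl 4-methoxy-2-propylbenzoate | CCCc1cc(OC)ccc1C(=O)OC | intermediate
4 | 4-methoxy-2-propylbenzoic acid | CCCc1cc(OC)ccc1C(=O)O | intermediate
5 | 2-bromo-4-hydroxybenzoic acid | OC(=O)c1ccc(O)cc1Br | starting material
6 | benzyl 2-bromo-4-hydroxybenzoate | O=C(OCc1ccccc1)c1ccc(O)cc1Br | intermediate
7 | benzyl 2-bromo-4-[(4-methoxy-2-propylbenzoyl)oxy]benzoate | CCCc1cc(OC)ccc1C(=O)Oc1ccc(C(=O)OCc2ccccc2)c(Br)c1 | intermediate
8 | pentylzinc bromide | CCCCC[Zn]Br | starting material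
9 | benzyl 4-[(4-methoxy-2-propylbenzoyl)oxy]-2-pentylbenzoate | CCCCCc1cc(OC(=O)c2ccc(OC)cc2CCC)ccc1C(=O)OCc1ccccc1 | intermediate
10 | 4-[(4-methoxy-2-propylbenzoyl)oxy]-2-pentylbenzoic acid | CCCCCc1cc(OC(=O)c2ccc(OC)cc2CCC)ccc1C(=O)O | intermediate
11 | 4-{[4-methoxy-2-propyl-6-(trifluoroacetoxy)benzoyl]oxy}-2-pentyl-6-(trifluoroacetoxy)benzoic acid | CCCCCc1cc(OC(=O)c2c(OC(=O)C(F)(F)F)cc(OC)cc2CCC)cc(OC(=O)C(F)(F)F)c1C(=O)O | intermediate
12 | stenosporic acid, 2-hydroxy-4-[(2-hydroxy-4-methoxy-6-propylbenzoyl)oxy]-6-pentylbenzoic acid | CCCCCc1cc(OC(=O)c2c(O)cc(OC)cc2CCC)cc(O)c1C(=O)O | target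

## Step count and risk

Total step count: 7. Longest linear sequence: 6 steps (1, 3, 4, 7, 9, 10, 12 through steps 1, 2, 4, 5, 6, 7); the ring B branch (5, 6) joins at step 4.

**Step 7 (key step).** The most likely failure is a stalled or misdirected second oxygenation. The depside carbonyl is a weak donor, twisted by the ortho propyl group and attached to an electron-poor aryloxy group, so metalation of ring A may lag behind that of ring B. While the substrate waits, four side processes can intervene: six-membered metalation at ring B C5, attack of the iodane on the anisole ring, acyl transfer from the mixed anhydride of the carboxyl group, and benzylic oxidation of the pentyl chain with closure onto the carboxyl group.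

The fallback sets out from 3, rejoins the route at 12, and uses the hydroxylation only where it is known, on a single alkyl benzoate. Ester 3 with [RuCl2(p-cymene)]2, PhI(OCOCF3)2 and CF3CO2H/(CF3CO)2O at 80 °C should give methyl 4-methoxy-2-propyl-6-(trifluoroacetoxy)benzoate F1, which is not isolated and which aqueous workup should open to methyl 2-hydroxy-4-methoxy-6-propylbenzoate F2. KOH in aqueous DMSO at 90 °C and cold acidification should then give 2-hydroxy-4-methoxy-6-propylbenzoic acid F3. Purchased 2,4-dihydroxy-6-pentylbenzoic acid F4 would be benzylated (benzyl bromide, KHCO3, DMF) to benzyl 2,4-dihydroxy-6-pentylbenzoate F5, in which only the 4-OH is free of hydrogen bonding. Condensation of F3 with F5 by (CF3CO)2O in toluene at rt, the classical depside coupling, should give benzyl 2-hydroxy-4-[(2-hydroxy-4-methoxy-6-propylbenzoyl)oxy]-6-pentylbenzoate F6. Hydrogenolysis (H2, 10% Pd/C, EtOAc) then arrives at 12.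

**Step 5.** The likely failure is hydrodebromination: beta-hydride elimination from the pentyl-palladium intermediate followed by C-H reductive elimination, favoured because the ester beside the bromide slows transmetalation. Ionisation of the benzyl ester by zerovalent palladium is a lesser concern. The fallback sets out from 7 and rejoins at 10. Sonogashira coupling of 7 with pent-1-yne (PdCl2(PPh3)2, CuI, Et3N, THF, 50 °C) should give benzyl 4-[(4-methoxy-2-propylbenzoyl)oxy]-2-(pent-1-yn-1-yl)benzoate F7. Hydrogenation (H2, 10% Pd/C, EtOAc) then saturates the alkyne and cleaves the benzyl ester in one operation, replacing steps 5 and 6.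

**Step 4.** The likely failure is rearrangement of the activated acid to an unreactive N-acylurea, because acyl transfer from the ortho-propyl acid to the electron-poor phenol is slow. The fallback sets out from 4 and rejoins at 7. (COCl)2 with catalytic DMF in CH2Cl2 should give 4-methoxy-2-propylbenzoyl chloride F8, which acylates 6 with Et3N and catalytic DMAP in CH2Cl2 at 0 °C.

**Step 3.** The likely failure is over-alkylation at the phenol oxygen, which is acidified by the para carboxyl group. The fallback sets out from 5 and rejoins at 6: acid-catalysed esterification with benzyl alcohol (TsOH, toluene, water removed azeotropically), under which a phenol is not etherified. This fallback makes no new compound, which is recorded as F0.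

## Further compounds

F1 | step 7 | methyl 4-methoxy-2-propyl-6-(trifluoroacetoxy)benzoate | CCCc1cc(OC)cc(OC(=O)C(F)(F)F)c1C(=O)OC
F2 | step 7 | methyl 2-hydroxy-4-methoxy-6-propylbenzoate | CCCc1cc(OC)cc(O)c1C(=O)OC
F3 | step 7 | 2-hydroxy-4-methoxy-6-propylbenzoic acid | CCCc1cc(OC)cc(O)c1C(=O)O
F4 | step 7 | 2,4-dihydroxy-6-pentylbenzoic acid | CCCCCc1cc(O)cc(O)c1C(=O)O
F5 | step 7 | benzyl 2,4-dihydroxy-6-pentylbenzoate | CCCCCc1cc(O)cc(O)c1C(=O)OCc1ccccc1
F6 | step 7 | benzyl 2-hydroxy-4-[(2-hydroxy-4-methoxy-6-propylbenzoyl)oxy]-6-pentylbenzoate | CCCCCc1cc(OC(=O)c2c(O)cc(OC)cc2CCC)cc(O)c1C(=O)OCc1ccccc1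
F7 | step 5 | benzyl 4-[(4-methoxy-2-propylbenzoyl)oxy]-2-(pent-1-yn-1-yl)benzoate | CCCC#Cc1cc(OC(=O)c2ccc(OC)cc2CCC)ccc1C(=O)OCc1ccccc1
F8 | step 4 | 4-methoxy-2-propylbenzoyl chloride | CCCc1cc(OC)ccc1C(Cl)=O
F0 | step 3 | none | none
A1 | alternative 1 | 1,3-dimethoxy-1-(trimethylsilyloxy)buta-1,3-diene | COC(=C)C=C(OC)O[Si](C)(C)C
A2 | alternative 1 | benzyl 2-(tert-butyldimethylsilyloxy)-4-(hex-2-ynoyloxy)-6-pentylbenzoate | CCCC#CC(=O)Oc1cc(O[Si](C)(C)C(C)(C)C)c(C(=O)OCc2ccccc2)c(CCCCC)c1
A3 | alternative 1 | benzyl 2-(tert-butyldimethylsilyloxy)-4-[(2-hydroxy-4-methoxy-6-propylbenzoyl)oxy]-6-pentylbenzoate | CCCc1cc(OC)cc(O)c1C(=O)Oc1cc(O[Si](C)(C)C(C)(C)C)c(C(=O)OCc2ccccc2)c(CCCCC)c1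
A4 | alternative 2 | 1-fluoro-3,5-dimethoxybenzene | COc1cc(F)cc(OC)c1
A5 | alternative 2 | 3,5-dimethoxybenzyne | COC1=CC(OC)=CC#C1
A6 | alternative 2 | pentylmagnesium bromide | CCCCC[Mg]Br
A7 | alternative 2 | 2,4-dimethoxy-6-pentylbenzoic acid | CCCCCc1cc(OC)cc(OC)c1C(=O)O
A8 | alternative 3 | 2,2-dimethyl-6-(2,4-dioxoheptyl)-4H-1,3-dioxin-4-one | CCCC(=O)CC(=O)CC1=CC(=O)OC(C)(C)O1
A9 | alternative 3 | benzyl 2,4-dihydroxy-6-pentylbenzoate | CCCCCc1cc(O)cc(O)c1C(=O)OCc1ccccc1
A10 | alternative 3 | dec-1-ene-1,3,5,7-tetrone (acylketene) | O=C=CC(=O)CC(=O)CC(=O)CCC
A11 | alternative 3 | benzyl 2-hydroxy-6-pentyl-4-[(3,5,7-trioxodecanoyl)oxy]benzoate | CCCCCc1cc(OC(=O)CC(=O)CC(=O)CC(=O)CCC)cc(O)c1C(=O)OCc1ccccc1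
A12 | alternative 3 | benzyl 4-[(2,4-dihydroxy-6-propylbenzoyl)oxy]-2-hydroxy-6-pentylbenzoate | CCCCCc1cc(OC(=O)c2c(O)cc(O)cc2CCC)cc(O)c1C(=O)OCc1ccccc1
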